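A neighbouring flask ran with 0.15 mM of acid in place of 0.600 mM, so I want one number that reads both flasks.

    substrate + acid → weak acid + acid + product (k1 = 12 /M/min)
    weak acid ⇌ conjugate base + acid, settled at all times (K2 = 1.0 × 10⁻⁴ M)
    substrate → weak acid + product (k3 = 0.0027 /min)
    weak acid → by-product carried off (k4 = 0.11 /min)

substrate 20 mM (fed, over 3.0 h); acid 0.600 mM; time 3.0 h

- part of the substrate that has reacted at 3.0 h
- pH of the solution at 3.0 h

I follow one molecule of substrate to its fork: it leaves by the acid-carried step, which gives the acid back, or by the bare step without acid. Turned round, the question is what would let the bare step take the larger share. Acid would have to stand below H\*, the even-odds acid 0.225 mM, defined as the bare constant over the acid-carried constant. This flask's charge is 2.67 times that, higher than H\*, so reckoned at that charge the acid-carried step gets 72.7% of the molecules.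

I hold acid at its charge as an estimate, because weak acid has a half-life of 0.11 h by its removal step alone, much shorter than the 1.6 h of substrate by the acid-carried step alone with acid as charged. The two exits then add to one pseudo-first-order constant, 0.00990 /min. Fed molecules have ages spread evenly from nothing to 3.0 h, and averaging their survival over those ages leaves 46.7% of the substrate. I therefore commit to 53.3% reacted. The forecast says 53.8%, slightly above mine, and pH 3.21, reasoning that “the weak acid is removed quickly and its dissociation is suppressed”.

The simulation gives 56.8% and pH 3.14, with acid in this flask at 120% of its charge, still higher than H\*. The neighbouring flask's charge of 0.15 mM lies lower than H\*, so reckoned at that charge the same fork gives the acid-carried step 40.0% of its molecules. With acid held at that charge, its constant is 0.00450 /min, and the same average leaves 68.5%, which I reckon as 31.5% reacted. That neighbouring flask gives 40.8%, and its acid ends at 235% of its own charge, which is 0.352 mM, higher than H\*.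

(The numbers of this flask were set for the occasion; the rest is arithmetic.)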